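# Proposed synthesis of (2R,3R)-3,5-dihydroxy-2-(3-hydroxy-4-methoxyphenyl)-7-methoxy-6-(3-methylbut-2-en-1-yl)chroman-4-one (15)

## Analysis of the target

Compound 15 is a trans-dihydroflavonol: a chroman-4-one (benzo ring A fused to the oxygen heterocycle C) with the 3-hydroxy-4-methoxyphenyl ring B on C2 and a hydroxyl on C3, both equatorial, absolute configuration 2R,3R. Ring A is fully differentiated: a 5-OH chelated to the C4 carbonyl, a prenyl group on C6, a 7-OMe and a free C8–H. The two stereocentres are contiguous and both labile: C3 is α to the ketone (enolisation), and C2 is β to it and bound to O1, so an enolate of ring C can expel the ring oxygen and open the ring. The sensitive groups are the prenyl double bond (electrophilic oxidants; acid closes it onto O5 to a chroman), the α-ketol (base and air lead to the flavonol) and the free OH groups. The difficulties are three: setting C2 and C3 in absolute and relative terms without basic or acidic ring-C chemistry; placing the prenyl group on C6 and not C8, which in any closure of ring C on a 2,6-dioxygenated aryl ketone means telling two ortho oxygens apart; and oxygenating C3 next to an oxidisable alkene. The structure invites one move: C2 and C3 are the β- and α-carbons of the C4 carbonyl, that is, the two carbons of the C2=C3 bond of a flat 4H-chromen-4-one. Ring B (at C2) and the hydroxyl oxygen (at C3) can therefore be added across that bond in one three-component operation. A second feature serves it: O5 and C6 are ortho, so a C5 unit parked on O5 can be relayed to C6 by a [3,3] shift once ring C is closed.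

## Retrosynthetic reasoning

**15 ⇒ 7 + 11 + one oxygen atom.** The C2–C1′ bond and the C3–OH bond are cut together. Removing ring B and the hydroxyl from the β- and α-carbons leaves the achiral, planar chromone 7, which already holds the complete A/C skeleton with the prenyl group on C6. Forward, a chiral rhodium catalyst adds the aryl group of 11 to C2, the enolate is trapped on oxygen as silyl enol ether 13, and an electrophilic oxygen donor attacks C3=C4 anti to the new aryl group (14). Buffered fluoride then unmasks the ketol and all phenols. This sets both stereocentres as a group (C2 by the catalyst, C3 by relay), joins the two halves, and needs no ring closure, so the 6-endo/5-exo and SN1 problems of chalcone-based routes do not arise. Transient O-silylation (12, 13) keeps ring C closed, since the enolate never exists as a free metal enolate.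

**7 ⇒ 6.** The C6–CH2 bond of the prenyl group is cut and the other terminus of the C5 unit is reconnected to O5 (aromatic Claisen rearrangement of a 1,1-dimethylallyl ether). This is cut here because ring C is already closed in 6: O1 is fixed, C4a is blocked, and the only ortho position open to the migrating group is C6. The rearrangement also unveils the chelated 5-OH. It is placed before the key step so that the thermal step runs on a robust achiral chromone and the key step ends the synthesis.

**6 ⇒ 5 ⇒ 3 (through 4).** The alkene of 6 comes from the alkyne of 5 by semi-hydrogenation. The alkyne form is carried through ring closure because the propargylic ether does not rearrange at the temperatures needed. Ring C of 5 is cut at O1–C2 and C2–C3: C2 is a one-carbon unit condensed onto the acetyl group of 3 (enaminone 4), and the only free phenol of 3 closes the ring. The ether oxygen of 3 thus becomes O5 without ambiguity.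

**3 ⇒ 1 + 2.** The O–C bond of the tertiary propargylic ether is cut. Compound 1 has two equivalent ortho hydroxyls, so mono-alkylation gives a single product and decides, in the first step, which oxygen will be O1 and which O5. This is what secures the 6-prenyl pattern.

**11 ⇒ 9 ⇒ 8 (through 10).** The C–Zn bond comes from the C–Br bond of 9 by halogen–lithium exchange and transmetalation. The phenol of 8 is masked as a silyl ether so that it falls off in the same fluoride treatment that ends the key step.

## Alternatives that were turned down

**Alternative 1:** the textbook route cuts O1–C2 last. A Claisen–Schmidt condensation would give chalcone A1, an enantioselective nucleophilic (Juliá–Colonna-type) epoxidation would give epoxy ketone A2, and removal of the phenol protecting groups with 6-endo opening of the epoxide at the benzylic carbon would give 15. It was turned down for four reasons.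
- The 2′,6′-dioxygenated aryl ketone of A1 is twisted out of conjugation and electron-rich, which makes hydroperoxide addition slow.
- The closure must invert the benzylic carbon cleanly, but the p-methoxy-substituted ring B favours ionisation (loss of the C2 configuration), and 5-exo attack at the α-carbon competes.
- The two ortho oxygens must be distinguished by protecting groups to decide 6- against 8-prenyl.
- The acid that removes those groups and drives the closure also cyclises the prenyl group onto O5. The sequence would run to nine or more linear steps.

**Alternative 2:** cut C2–C3. A catalytic asymmetric syn-selective direct aldol reaction of an α-hydroxy aryl ketone would give diol A3, and a Mitsunobu cyclodehydration would close O1–C2 with inversion to reach 15 after desilylation. It was turned down for three reasons.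
- The donor is a di-ortho-substituted, chelated ketone that enolises poorly.
- The acceptor is an electron-rich benzaldehyde, so the aldol is reversible and prone to dehydration.
- Activation of a p-methoxybenzylic carbinol under Mitsunobu conditions proceeds with partial ionisation, competes with epoxide formation by the neighbouring hydroxyl, and again leaves two phenols to choose from.

**Alternative 3:** cut C3–C4. An N-heterocyclic-carbene-catalysed intramolecular crossed benzoin reaction of the racemic dialdehyde A4 would close ring C and set C3, and the configurationally labile α-aryloxy aldehyde centre would make it a dynamic kinetic resolution. It was turned down for four reasons.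
- The acyl-anion role is likely to be taken by the more reactive aliphatic aldehyde, which would put the carbonyl on C3 instead of C4.
- The 2,6-disubstituted aryl aldehyde is hindered.
- The ketol produced can isomerise through the enediol.
- A4 itself needs a long synthesis that includes the same differentiation of two ortho oxygens.

Key step: step 7

Assumption: (S)-BINAP is taken to deliver the aryl group to the chromone face that leads to the 2S silyl enol ether 13, by analogy with the sense known for cyclic enones; if a model run shows the opposite sense, (R)-BINAP is used.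

## Route

Step 1
Reactants: 1 2′,6′-dihydroxy-4′-methoxyacetophenone; 2 3-chloro-3-methylbut-1-yne
Product: 3 1-[2-hydroxy-4-methoxy-6-[(2-methylbut-3-yn-2-yl)oxy]phenyl]ethan-1-one
Conditions: 2 (1.3 equiv), DBU (1.4 equiv), CuCl2·2H2O (1 mol%), MeCN, 0 °C → rt
Reagents that add atoms: none
Why: Copper-catalysed O-propargylation of a phenoxide with a tertiary propargylic chloride (via a copper allenylidene); the two hydroxyls of 1 are equivalent, and after the first alkylation the remaining one is strongly chelated and hindered, so the mono-ether should dominate.

Step 2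
Reactants: 3 1-[2-hydroxy-4-methoxy-6-[(2-methylbut-3-yn-2-yl)oxy]phenyl]ethan-1-one
Product: 5 7-methoxy-5-[(2-methylbut-3-yn-2-yl)oxy]-4H-chromen-4-one, via enaminone 4 (not isolated)
Conditions: Me2NCH(OMe)2 (3 equiv), PhMe, 80 °C; evaporate; AcOH, 50 °C
Reagents that add atoms: N,N-dimethylformamide dimethyl acetal, COC(OC)N(C)C
Why: Enaminone formation at the acetyl group, then acid-promoted oxa-Michael addition of the only free phenol and loss of dimethylamine (standard chromone synthesis); the ether oxygen necessarily becomes O5, and the tertiary propargylic ether should tolerate weak acid and 80 °C.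

Step 3
Reactants: 5 7-methoxy-5-[(2-methylbut-3-yn-2-yl)oxy]-4H-chromen-4-one
Product: 6 7-methoxy-5-[(2-methylbut-3-en-2-yl)oxy]-4H-chromen-4-one
Conditions: H2 (1 atm), Lindlar catalyst, quinoline, EtOAc, rt, stopped after 1 equiv of H2
Reagents that add atoms: none
Why: Lindlar semi-hydrogenation of a terminal alkyne; the vinylogous-ester C2=C3 bond of the chromone is not reduced by the poisoned catalyst.

Step 4
Reactants: 6 7-methoxy-5-[(2-methylbut-3-en-2-yl)oxy]-4H-chromen-4-one
Product: 7 5-hydroxy-7-methoxy-6-(3-methylbut-2-en-1-yl)-4H-chromen-4-one
Conditions: degassed xylenes, 130 °C, Ar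
Reagents that add atoms: none
Why: Aromatic Claisen rearrangement of an aryl 1,1-dimethylallyl ether, which gives the normal prenyl group at the ortho carbon; C4a is blocked, so the [3,3] shift can end only on C6, and enolisation then gives the chelated 5-OH.

Step 5
Reactants: 8 5-bromo-2-methoxyphenol
Product: 9 (5-bromo-2-methoxyphenoxy)(tert-butyl)dimethylsilane
Conditions: TBSCl (1.2 equiv), imidazole (2 equiv), DMF, rt
Reagents that add atoms: tert-butyldimethylsilyl chloride, CC(C)(C)[Si](C)(C)Cl
Why: Standard silylation of a phenol; the aryl silyl ether is inert to organolithium and organozinc reagents at low temperature and is cleaved by fluoride at the end.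

Step 6
Reactants: 9 (5-bromo-2-methoxyphenoxy)(tert-butyl)dimethylsilane
Product: 11 [3-(tert-butyldimethylsilyloxy)-4-methoxyphenyl]zinc chloride, via aryllithium 10 (not isolated)
Conditions: n-BuLi (1.05 equiv), THF, −78 °C; ZnCl2 (1.1 equiv, THF), −78 °C → rt; titrated THF solution used directly
Reagents that add atoms: zinc chloride, Cl[Zn]Cl
Why: Bromine–lithium exchange followed by transmetalation to zinc; the silyloxy group is meta to the metal, so no silyl migration to carbon is possible.

Step 7
Reactants: 7 5-hydroxy-7-methoxy-6-(3-methylbut-2-en-1-yl)-4H-chromen-4-one; 11 [3-(tert-butyldimethylsilyloxy)-4-methoxyphenyl]zinc chloride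
Product: 15 (2R,3R)-3,5-dihydroxy-2-(3-hydroxy-4-methoxyphenyl)-7-methoxy-6-(3-methylbut-2-en-1-yl)chroman-4-one, via silyl ether 12 (not isolated), via silyl enol ether 13 (not isolated), via silyloxy epoxide 14 (not isolated)
Conditions: NaH (1.05 equiv), THF, 0 °C, then TMSCl (4 equiv); [RhCl(C2H4)2]2 (2.5 mol%), (S)-BINAP (5.5 mol%), 11 (2 equiv), THF, 20 °C; hexane, filtration under Ar, solvent change to CH2Cl2; DMDO (1.05 equiv, acetone), −78 °C; TBAF/AcOH (1:1, 4 equiv), THF, 0 °C
Reagents that add atoms: dimethyldioxirane, CC1(C)OO1
Why: The phenoxide of 7 is silylated to 12; an aryl–rhodium(I) species formed by transmetalation from 11 inserts the C2=C3 bond of 12 (1,4-carbometalation), and the resulting oxa-π-allyl/zinc enolate is silylated on oxygen by TMSCl to give 13, which turns the catalyst over and prevents β-elimination of the ring oxygen (ring opening, racemisation). The closest known reaction types are the Rh/BINAP-catalysed asymmetric 1,4-addition of arylzinc chlorides with chlorosilane trapping on heteroatom-substituted cyclic enones, the Rh-catalysed enantioselective conjugate arylation of chromones, and the Rubottom oxidation of flavanone silyl enol ethers. C2 is set by the ligand, which selects the enantioface of the flat chromone (2S in 13, which corresponds to 2R in 15 after the CIP priority change). C3 is set by relay: DMDO should transfer oxygen to the C3=C4 face anti to the C2 aryl group to give 14, and fluoride-induced collapse of 14 keeps that C3–O bond, so the hydroxyl ends trans to the aryl group. Trans is also the thermodynamic isomer, so a minor cis component could be equilibrated through the enol. No ring of the target is closed in this step; the only ring formed is the transient oxirane of 14 (concerted oxygen transfer), which is opened on desilylation. The step needs chemoselectivity for the silyl enol ether over the prenyl alkene, which the far higher nucleophilicity of the doubly oxygen-substituted enol ether at −78 °C with one equivalent of oxidant should secure. Buffered fluoride removes the two trimethylsilyl groups and the aryl TBS group without base-induced opening of ring C.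

## Compound list

1 | 2′,6′-dihydroxy-4′-methoxyacetophenone | CC(=O)c1c(O)cc(OC)cc1O | starting material
2 | 3-chloro-3-methylbut-1-yne | CC(C)(Cl)C#C | starting material
3 | 1-[2-hydroxy-4-methoxy-6-[(2-methylbut-3-yn-2-yl)oxy]phenyl]ethan-1-one | CC(=O)c1c(O)cc(OC)cc1OC(C)(C)C#C | intermediate
4 | (E)-3-(dimethylamino)-1-[2-hydroxy-4-methoxy-6-[(2-methylbut-3-yn-2-yl)oxy]phenyl]prop-2-en-1-one | CN(C)/C=C/C(=O)c1c(O)cc(OC)cc1OC(C)(C)C#C | intermediate
5 | 7-methoxy-5-[(2-methylbut-3-yn-2-yl)oxy]-4H-chromen-4-one | COc1cc2OC=CC(=O)c2c(OC(C)(C)C#C)c1 | intermediate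
6 | 7-methoxy-5-[(2-methylbut-3-en-2-yl)oxy]-4H-chromen-4-one | COc1cc2OC=CC(=O)c2c(OC(C)(C)C=C)c1 | intermediate
7 | 5-hydroxy-7-methoxy-6-(3-methylbut-2-en-1-yl)-4H-chromen-4-one | COc1cc2OC=CC(=O)c2c(O)c1CC=C(C)C | intermediate
8 | 5-bromo-2-methoxyphenol | COc1ccc(Br)cc1O | starting material
9 | (5-bromo-2-methoxyphenoxy)(tert-butyl)dimethylsilane | COc1ccc(Br)cc1O[Si](C)(C)C(C)(C)C | intermediate
10 | [3-(tert-butyldimethylsilyloxy)-4-methoxyphenyl]lithium | COc1ccc([Li])cc1O[Si](C)(C)C(C)(C)C | intermediate
11 | [3-(tert-butyldimethylsilyloxy)-4-methoxyphenyl]zinc chloride | COc1ccc([Zn]Cl)cc1O[Si](C)(C)C(C)(C)C | intermediate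
12 | 7-methoxy-6-(3-methylbut-2-en-1-yl)-5-(trimethylsilyloxy)-4H-chromen-4-one | COc1cc2OC=CC(=O)c2c(O[Si](C)(C)C)c1CC=C(C)C | intermediate
13 | (2S)-2-[3-(tert-butyldimethylsilyloxy)-4-methoxyphenyl]-7-methoxy-6-(3-methylbut-2-en-1-yl)-4,5-bis(trimethylsilyloxy)-2H-chromene | COc1ccc([C@H]2Oc3cc(OC)c(CC=C(C)C)c(O[Si](C)(C)C)c3C(O[Si](C)(C)C)=C2)cc1O[Si](C)(C)C(C)(C)C | intermediate
14 | 3,4-epoxide of 13, oxirane oxygen on C3 and C4 on the face trans to the C2 aryl group, C4 bearing the trimethylsilyloxy group | COc1ccc([C@H]2Oc3cc(OC)c(CC=C(C)C)c(O[Si](C)(C)C)c3[C@]4(O[Si](C)(C)C)O[C@H]24)cc1O[Si](C)(C)C(C)(C)C | intermediate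
15 | (2R,3R)-3,5-dihydroxy-2-(3-hydroxy-4-methoxyphenyl)-7-methoxy-6-(3-methylbut-2-en-1-yl)chroman-4-one | COc1ccc([C@H]2Oc3cc(OC)c(CC=C(C)C)c(O)c3C(=O)[C@@H]2O)cc1O | target

## Step count and risk

Total step count: 7. Longest linear sequence: 5 steps (steps 1, 2, 3, 4 and 7); the ring-B branch is steps 5 and 6.

**Step 7 (key step).** Carbometalation of an electron-rich chromone with a peri silyloxy group may be slow or poorly enantioselective. The silyl enol ether may hydrolyse before oxidation. Oxygen transfer to the prenyl double bond may compete with oxidation of the enol ether. The fallback separates the three events and sets out from 9 and 7. Aryllithium 10, made from 9 as in step 6, is quenched with triisopropyl borate and hydrolysed to [3-(tert-butyldimethylsilyloxy)-4-methoxyphenyl]boronic acid F1. A base-free Rh(I)/chiral bisphosphine 1,4-addition of F1 to 7 in toluene/water, with protonation in situ, should give (2S)-2-[3-(tert-butyldimethylsilyloxy)-4-methoxyphenyl]-5-hydroxy-7-methoxy-6-(3-methylbut-2-en-1-yl)chroman-4-one F2. Soft enolisation of F2 (TMSOTf, Et3N, CH2Cl2, −20 °C) silylates both the 5-OH and the ketone and returns to the route at 13. If the dioxirane stage is what fails, F2 is instead deprotonated (LiHMDS, 2.2 equiv, THF, −78 °C) and hydroxylated with 2-(phenylsulfonyl)-3-phenyloxaziridine, which does not epoxidise the prenyl group. This should give (2R,3R)-2-[3-(tert-butyldimethylsilyloxy)-4-methoxyphenyl]-3,5-dihydroxy-7-methoxy-6-(3-methylbut-2-en-1-yl)chroman-4-one F3, and TBAF/AcOH returns it to the route at 15.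

**Step 1.** O-alkylation of a chelated, hindered phenoxide by a tertiary electrophile may be slow; elimination of 2 to the enyne and double alkylation may compete. The fallback sets out from 1 and changes the bond-forming event to a palladium(0)-catalysed allylic etherification with tert-butyl 2-methylbut-3-en-2-yl carbonate, which under kinetic control should give the branched ether 1-[2-hydroxy-4-methoxy-6-[(2-methylbut-3-en-2-yl)oxy]phenyl]ethan-1-one F4. Condensation with the formamide acetal below 70 °C would give (E)-3-(dimethylamino)-1-[2-hydroxy-4-methoxy-6-[(2-methylbut-3-en-2-yl)oxy]phenyl]prop-2-en-1-one F5, and mild acid closes ring C. The route is rejoined at 6, and step 3 is then not needed.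

**Step 2.** Acid may cleave the tertiary propargylic ether during ring closure, or the aryl propargyl ether may cyclise thermally to a 2,2-dimethylchromene. The fallback sets out from 3 and avoids both heat and acid. C-formylation with ethyl formate (NaH, THF, 0 °C → rt) and neutral work-up should give the hemiacetal 2-hydroxy-7-methoxy-5-[(2-methylbut-3-yn-2-yl)oxy]chroman-4-one F6. Dehydration under non-acidic conditions (MsCl, Et3N, 0 °C) returns to the route at 5.

**Step 4.** The tertiary allyl ether may fragment (loss of the C5 unit) instead of rearranging. The group may migrate through the blocked C4a position on to C8. Traces of acid may cyclise the product onto the prenyl double bond. The fallback sets out from 1 and installs the prenyl group by cross-coupling instead of sigmatropic relay. Condensation of 1 with the formamide acetal would give (E)-3-(dimethylamino)-1-(2,6-dihydroxy-4-methoxyphenyl)prop-2-en-1-one F7, which closes to 5-hydroxy-7-methoxy-4H-chromen-4-one F8. Iodination ortho to the free 5-OH (BnMe3N·ICl2, CaCO3, CH2Cl2/MeOH) should give 5-hydroxy-6-iodo-7-methoxy-4H-chromen-4-one F9. Stille coupling with tributyl(3-methylbut-2-en-1-yl)stannane (Pd(PPh3)4, DMF, 80 °C) returns to the route at 7.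

## Further compounds

F1 | step 7 | [3-(tert-butyldimethylsilyloxy)-4-methoxyphenyl]boronic acid | COc1ccc(B(O)O)cc1O[Si](C)(C)C(C)(C)C
F2 | step 7 | (2S)-2-[3-(tert-butyldimethylsilyloxy)-4-methoxyphenyl]-5-hydroxy-7-methoxy-6-(3-methylbut-2-en-1-yl)chroman-4-one | COc1ccc([C@H]2Oc3cc(OC)c(CC=C(C)C)c(O)c3C(=O)C2)cc1O[Si](C)(C)C(C)(C)C
F3 | step 7 | (2R,3R)-2-[3-(tert-butyldimethylsilyloxy)-4-methoxyphenyl]-3,5-dihydroxy-7-methoxy-6-(3-methylbut-2-en-1-yl)chroman-4-one | COc1ccc([C@H]2Oc3cc(OC)c(CC=C(C)C)c(O)c3C(=O)[C@@H]2O)cc1O[Si](C)(C)C(C)(C)C
F4 | step 1 | 1-[2-hydroxy-4-methoxy-6-[(2-methylbut-3-en-2-yl)oxy]phenyl]ethan-1-one | CC(=O)c1c(O)cc(OC)cc1OC(C)(C)C=C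
F5 | step 1 | (E)-3-(dimethylamino)-1-[2-hydroxy-4-methoxy-6-[(2-methylbut-3-en-2-yl)oxy]phenyl]prop-2-en-1-one | CN(C)/C=C/C(=O)c1c(O)cc(OC)cc1OC(C)(C)C=C
F6 | step 2 | 2-hydroxy-7-methoxy-5-[(2-methylbut-3-yn-2-yl)oxy]chroman-4-one (racemic hemiacetal) | COc1cc2OC(O)CC(=O)c2c(OC(C)(C)C#C)c1
F7 | step 4 | (E)-3-(dimethylamino)-1-(2,6-dihydroxy-4-methoxyphenyl)prop-2-en-1-one | CN(C)/C=C/C(=O)c1c(O)cc(OC)cc1O
F8 | step 4 | 5-hydroxy-7-methoxy-4H-chromen-4-one | COc1cc(O)c2C(=O)C=COc2c1
F9 | step 4 | 5-hydroxy-6-iodo-7-methoxy-4H-chromen-4-one | COc1cc2OC=CC(=O)c2c(O)c1I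
A1 | alternative 1 | (E)-1-[4-methoxy-2,6-bis(methoxymethoxy)-3-(3-methylbut-2-en-1-yl)phenyl]-3-[4-methoxy-3-(methoxymethoxy)phenyl]prop-2-en-1-one | COCOc1c(CC=C(C)C)c(OC)cc(OCOC)c1C(=O)/C=C/c1ccc(OC)c(OCOC)c1
A2 | alternative 1 | [4-methoxy-2,6-bis(methoxymethoxy)-3-(3-methylbut-2-en-1-yl)phenyl][(2R,3S)-3-[4-methoxy-3-(methoxymethoxy)phenyl]oxiran-2-yl]methanone | COCOc1c(CC=C(C)C)c(OC)cc(OCOC)c1C(=O)[C@@H]1O[C@H]1c1ccc(OC)c(OCOC)c1
A3 | alternative 2 | (2R,3S)-3-[3-(tert-butyldimethylsilyloxy)-4-methoxyphenyl]-1-[2,6-dihydroxy-4-methoxy-3-(3-methylbut-2-en-1-yl)phenyl]-2,3-dihydroxypropan-1-one | COc1cc(O)c(C(=O)[C@H](O)[C@@H](O)c2ccc(OC)c(O[Si](C)(C)C(C)(C)C)c2)c(O)c1CC=C(C)C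
A4 | alternative 3 | 2-[1-[3-(tert-butyldimethylsilyloxy)-4-methoxyphenyl]-2-oxoethoxy]-4-methoxy-6-(methoxymethoxy)-5-(3-methylbut-2-en-1-yl)benzaldehyde (racemic) | O=CC(Oc1cc(OC)c(CC=C(C)C)c(OCOC)c1C=O)c1ccc(OC)c(O[Si](C)(C)C(C)(C)C)c1
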